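**Strategy.** Ring B is closed last at C4–C4a. In the target, C3 carries two CH2 groups: C4, bonded to C4a of ring A, and C3a, bearing OH. Both are the CH2O arms of a 3-substituted oxetane. An aryllithium generated at C4a of ring A therefore opens the oxetane in one operation: it forms C4–C4a, closes ring B, frees C3a–OH and creates C3 by choosing between two diastereotopic CH2 groups. The precursor is the ring A bromide whose C1 carries the protected syringyl ring and whose C2 carries the oxetan-3-yl group and a CH2OSi(i-Pr)3 arm. C1 and C2 come from one enamine-catalysed quinone methide addition.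

Key step: step 11

Remark 1: tetralin locants of the target are used for all intermediates (C1 aryl-bearing, C2 with arm C2a, C3 with arm C3a, C4; ring A = C4a–C8a, ring B the saturated ring).

Remark 2: the C2a oxygen is carried as a triisopropylsilyl ether, not as an electron-rich benzyl-type ether. Its oxygen should neither chelate the aryllithium nor attack the BF3-activated oxetane, and fluoride removal avoids an oxidative deprotection next to the doubly benzylic C1–H.

Remark 3: the sulfate monoesters 21 and 22 are handled as sodium salts and drawn as free acids; 22 is released on an acidic resin.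

Step 1
Reactants: 1 4-bromo-2,6-dimethoxyphenol
Product: 2 2-(benzyloxy)-5-bromo-1,3-dimethoxybenzene
Conditions: BnBr, K2CO3, DMF, rt
Reagents that add atoms: benzyl bromide, BrCc1ccccc1
Why: Williamson ether synthesis, in which the phenoxide displaces bromide from benzyl bromide; no stereocentre is involved.

Step 2
Reactants: 2 2-(benzyloxy)-5-bromo-1,3-dimethoxybenzene
Product: 4 3-(benzyloxy)-6-bromo-2,4-dimethoxybenzaldehyde, via aryllithium 3 (not isolated)
Conditions: LiN(i-Pr)2, THF, −78 °C; DMF, −78 → 0 °C; 1 M HCl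
Reagents that add atoms: N,N-dimethylformamide, CN(C)C=O
Why: Directed ortho-lithiation then formylation with DMF (Bouveault-type): the only ring C–H left lies between OMe and Br, which both acidify it, the two such positions are equivalent, and at −78 °C the ortho-bromoaryllithium should be trapped before it can lose LiBr.

Step 3
Reactants: 1 4-bromo-2,6-dimethoxyphenol
Product: 5 tert-butyl(4-bromo-2,6-dimethoxyphenoxy)dimethylsilane
Conditions: t-BuMe2SiCl, imidazole, DMF, rt
Reagents that add atoms: tert-butyldimethylsilyl chloride, CC(C)(C)[Si](C)(C)Cl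
Why: Imidazole-promoted silylation of a phenol; the silyl ether masks the acidic OH for the Grignard step and later triggers quinone methide formation.

Step 4
Reactants: 5 tert-butyl(4-bromo-2,6-dimethoxyphenoxy)dimethylsilane; 4 3-(benzyloxy)-6-bromo-2,4-dimethoxybenzaldehyde
Product: 7 racemic [3-(benzyloxy)-6-bromo-2,4-dimethoxyphenyl]{4-[(tert-butyldimethylsilyl)oxy]-3,5-dimethoxyphenyl}methanol, via Grignard reagent 6 (not isolated)
Conditions: Mg, I2 (cat.), THF, 50 °C; then 4, THF, −20 °C → rt; aq. NH4Cl
Reagents that add atoms: none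
Why: Grignard addition to an aldehyde, which should be faster than any reaction at the aryl bromide of 4; the new carbinol centre is racemic and is erased in step 5.

Step 5
Reactants: 7 racemic silyl-protected diaryl carbinol
Product: 9 4-{[3-(benzyloxy)-6-bromo-2,4-dimethoxyphenyl]methylidene}-2,6-dimethoxycyclohexa-2,5-dien-1-one, via phenol carbinol 8 (not isolated)
Conditions: Bu4NF, AcOH, THF, 0 °C; then pyridinium p-toluenesulfonate (cat.), MgSO4, CH2Cl2, rt; used crude
Reagents that add atoms: none
Why: Fluoride desilylation followed by acid-catalysed 1,6-dehydration of a para-hydroxybenzhydrol, which ionises easily between two electron-rich rings; the quinoid ring is symmetric, so the quinone methide has no E/Z isomers.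

Step 6
Reactants: 10 oxetan-3-one
Product: 11 2-(oxetan-3-ylidene)acetaldehyde
Conditions: Ph3P=CHCHO, CH2Cl2, rt
Reagents that add atoms: (triphenylphosphoranylidene)acetaldehyde, O=CC=P(c1ccccc1)(c1ccccc1)c1ccccc1
Why: Wittig olefination of a strained, highly electrophilic ketone with a stabilised ylide; the ketone is symmetric, so no alkene isomers arise.

Step 7
Reactants: 11 2-(oxetan-3-ylidene)acetaldehyde
Product: 12 2-(oxetan-3-yl)acetaldehyde
Conditions: H2 (1 atm), Pd/C, EtOAc, rt; filtered solution used directly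
Reagents that add atoms: none
Why: Heterogeneous catalytic hydrogenation, chemoselective for the conjugated C=C over the aldehyde; the volatile product is kept in solution.

Step 8
Reactants: 9 quinone methide; 12 2-(oxetan-3-yl)acetaldehyde
Product: 14 4-{(1R,2S)-1-[3-(benzyloxy)-6-bromo-2,4-dimethoxyphenyl]-3-hydroxy-2-(oxetan-3-yl)propyl}-2,6-dimethoxyphenol, via aldehyde 13 (not isolated)
Conditions: (S)-2-[diphenyl(trimethylsilyloxy)methyl]pyrrolidine (20 mol %), PhCO2H (20 mol %), CH2Cl2, 0 °C → rt; then MeOH, NaBH4, 0 °C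
Reagents that add atoms: none
Why: Enamine-catalysed asymmetric 1,6-conjugate addition of an aldehyde to a para-quinone methide, then borohydride reduction: attack on the E-enamine face remote from the diphenyl(silyloxy)methyl group should set C2 as S, the open synclinal approach known from enamine additions to nitroalkenes should set C1 as R, rearomatisation makes the addition irreversible, and reduction in the same flask removes the epimerisable aldehyde.

Step 9
Reactants: 14 phenol alcohol
Product: 15 (2S,3R)-3-[3-(benzyloxy)-6-bromo-2,4-dimethoxyphenyl]-3-[4-(benzyloxy)-3,5-dimethoxyphenyl]-2-(oxetan-3-yl)propan-1-ol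
Conditions: BnBr, K2CO3, DMF, rt
Reagents that add atoms: benzyl bromide, BrCc1ccccc1
Why: Williamson ether synthesis, chemoselective because K2CO3 deprotonates the phenol only and leaves the primary alcohol alone; no stereocentre is touched.

Step 10
Reactants: 15 primary alcohol
Product: 16 triisopropylsilyl ether of 15, the ring A bromide bearing the (1R,2S)-1-aryl-2-(oxetan-3-yl)-3-(silyloxy)propyl chain
Conditions: (i-Pr)3SiCl, imidazole, 4-(dimethylamino)pyridine (cat.), DMF, rt
Reagents that add atoms: triisopropylsilyl chloride, CC(C)[Si](Cl)(C(C)C)C(C)C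
Why: Silylation of a primary alcohol; the bulky silyl ether is inert to t-BuLi and to BF3 at low temperature and its oxygen is a poor donor.

Step 11
Reactants: 16 ring A bromide with oxetane
Product: 18 [(1R,2S,3S)-7-(benzyloxy)-1-[4-(benzyloxy)-3,5-dimethoxyphenyl]-6,8-dimethoxy-2-{[(triisopropylsilyl)oxy]methyl}-1,2,3,4-tetrahydronaphthalen-3-yl]methanol, via aryllithium 17 (not isolated)
Conditions: t-BuLi (2.1 equiv), THF, −78 °C; then BF3·OEt2 (1.5 equiv), −78 → −40 °C; aq. NH4Cl
Reagents that add atoms: none
Why: Proposed new method: bromine–lithium exchange at C4a outruns any reaction of the unactivated oxetane; BF3 then binds the oxetane oxygen and the aryl carbanion displaces it at one CH2 by backside attack, forming C4–C4a and leaving C3a–O–BF3Li, which work-up protonates. The closest known reactions are the BF3-promoted opening of oxetanes by aryllithiums, Parham cyclisations onto epoxides and alkyl halides, and catalytic intramolecular oxetane desymmetrisations. Ring B closes in the 6-exo-tet mode. A collinear C4a···C4–O array forces the unattacked CH2O arm (C3a) anti to C4a, that is equatorial on the forming ring, so each diastereotopic CH2 corresponds to one half-chair and C3 is set by substrate control from C1 and C2. The half-chair that keeps the C2 silyloxymethyl arm equatorial, trans to a pseudo-equatorial C1 aryl, should give 3S with C3a trans to C2a and cis to the aryl, whereas the other must turn both the C1 aryl and the C2 arm axial, the arm gauche to C4 and C8a. The step needs this group selectivity and site selectivity for C4a; the bulky, non-chelating silyl ether (no lithium–oxygen contact to pull the arm axial) is meant to secure the first, and the bromide, which places the carbanion on ring A and not on the more electron-rich pendant ring, secures the second.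

Step 12
Reactants: 18 tetralin alcohol
Product: 19 C3a benzyl ether of 18, (1R,2S,3S)-7-(benzyloxy)-1-[4-(benzyloxy)-3,5-dimethoxyphenyl]-3-[(benzyloxy)methyl]-6,8-dimethoxy-2-{[(triisopropylsilyl)oxy]methyl}tetralin
Conditions: NaH, BnBr, Bu4NI (cat.), THF/DMF, 0 °C → rt
Reagents that add atoms: benzyl bromide, BrCc1ccccc1
Why: Williamson ether synthesis on the sodium alkoxide of C3a–OH; the triisopropylsilyl group is too hindered to migrate to the neighbouring alkoxide.

Step 13
Reactants: 19 silyl ether
Product: 20 [(1R,2S,3S)-7-(benzyloxy)-1-[4-(benzyloxy)-3,5-dimethoxyphenyl]-3-[(benzyloxy)methyl]-6,8-dimethoxy-1,2,3,4-tetrahydronaphthalen-2-yl]methanol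
Conditions: Bu4NF, THF, rt
Reagents that add atoms: none
Why: Fluoride-mediated desilylation, orthogonal to the three benzyl ethers, which should free C2a–OH alone.

Step 14
Reactants: 20 C2a alcohol
Product: 21 hydrogen sulfate of 20 at C2a–O
Conditions: SO3·pyridine, pyridine, rt; cation-exchange resin (Na+ form), MeOH
Reagents that add atoms: sulfur trioxide–pyridine complex, O=S(=O)([O-])[n+]1ccccc1
Why: O-Sulfation of the only free hydroxyl with the sulfur trioxide–pyridine complex; the counter-ion is changed to sodium so that pyridine does not inhibit the hydrogenolysis.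

Step 15
Reactants: 21 tribenzyl sulfate
Product: 22 [(1R,2S,3S)-7-hydroxy-1-(4-hydroxy-3,5-dimethoxyphenyl)-3-(hydroxymethyl)-6,8-dimethoxy-1,2,3,4-tetrahydronaphthalen-2-yl]methyl hydrogen sulfate (CNP0111670.1)
Conditions: H2 (1 atm), Pd/C, MeOH, rt; cation-exchange resin (H+ form)
Reagents that add atoms: none
Why: Catalytic hydrogenolysis of two aryl benzyl ethers and one alkyl benzyl ether; the alkyl sulfate salt and the C1 diarylmethine should not be cleaved and no stereocentre is touched.

**Compound list**

1 | 4-bromo-2,6-dimethoxyphenol | COc1cc(Br)cc(OC)c1O | starting material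
2 | 2-(benzyloxy)-5-bromo-1,3-dimethoxybenzene | COc1cc(Br)cc(OC)c1OCc1ccccc1 | intermediate
3 | [3-(benzyloxy)-6-bromo-2,4-dimethoxyphenyl]lithium | COc1cc(Br)c([Li])c(OC)c1OCc1ccccc1 | intermediate
4 | 3-(benzyloxy)-6-bromo-2,4-dimethoxybenzaldehyde | COc1cc(Br)c(C=O)c(OC)c1OCc1ccccc1 | intermediate
5 | tert-butyl(4-bromo-2,6-dimethoxyphenoxy)dimethylsilane | COc1cc(Br)cc(OC)c1O[Si](C)(C)C(C)(C)C | intermediate
6 | {4-[(tert-butyldimethylsilyl)oxy]-3,5-dimethoxyphenyl}magnesium bromide | COc1cc([Mg]Br)cc(OC)c1O[Si](C)(C)C(C)(C)C | intermediate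
7 | racemic [3-(benzyloxy)-6-bromo-2,4-dimethoxyphenyl]{4-[(tert-butyldimethylsilyl)oxy]-3,5-dimethoxyphenyl}methanol | COc1cc(C(O)c2c(Br)cc(OC)c(OCc3ccccc3)c2OC)cc(OC)c1O[Si](C)(C)C(C)(C)C | intermediate
8 | racemic 4-{[3-(benzyloxy)-6-bromo-2,4-dimethoxyphenyl](hydroxy)methyl}-2,6-dimethoxyphenol | COc1cc(C(O)c2c(Br)cc(OC)c(OCc3ccccc3)c2OC)cc(OC)c1O | intermediate
9 | 4-{[3-(benzyloxy)-6-bromo-2,4-dimethoxyphenyl]methylidene}-2,6-dimethoxycyclohexa-2,5-dien-1-one | COC1=CC(=Cc2c(Br)cc(OC)c(OCc3ccccc3)c2OC)C=C(OC)C1=O | intermediate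
10 | oxetan-3-one | O=C1COC1 | starting material
11 | 2-(oxetan-3-ylidene)acetaldehyde | O=CC=C1COC1 | intermediate
12 | 2-(oxetan-3-yl)acetaldehyde | O=CCC1COC1 | intermediate
13 | (2S,3R)-3-[3-(benzyloxy)-6-bromo-2,4-dimethoxyphenyl]-3-(4-hydroxy-3,5-dimethoxyphenyl)-2-(oxetan-3-yl)propanal | COc1cc([C@@H]([C@H](C=O)C2COC2)c2c(Br)cc(OC)c(OCc3ccccc3)c2OC)cc(OC)c1O | intermediate
14 | 4-{(1R,2S)-1-[3-(benzyloxy)-6-bromo-2,4-dimethoxyphenyl]-3-hydroxy-2-(oxetan-3-yl)propyl}-2,6-dimethoxyphenol | COc1cc([C@@H]([C@H](CO)C2COC2)c2c(Br)cc(OC)c(OCc3ccccc3)c2OC)cc(OC)c1O | intermediate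
15 | (2S,3R)-3-[3-(benzyloxy)-6-bromo-2,4-dimethoxyphenyl]-3-[4-(benzyloxy)-3,5-dimethoxyphenyl]-2-(oxetan-3-yl)propan-1-ol | COc1cc([C@@H]([C@H](CO)C2COC2)c2c(Br)cc(OC)c(OCc3ccccc3)c2OC)cc(OC)c1OCc1ccccc1 | intermediate
16 | triisopropylsilyl ether of 15 (key-step precursor) | COc1cc([C@@H]([C@H](CO[Si](C(C)C)(C(C)C)C(C)C)C2COC2)c2c(Br)cc(OC)c(OCc3ccccc3)c2OC)cc(OC)c1OCc1ccccc1 | intermediate
17 | C4a-lithio compound from 16 (lithium in place of bromine) | COc1cc([C@@H]([C@H](CO[Si](C(C)C)(C(C)C)C(C)C)C2COC2)c2c([Li])cc(OC)c(OCc3ccccc3)c2OC)cc(OC)c1OCc1ccccc1 | intermediate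
18 | [(1R,2S,3S)-7-(benzyloxy)-1-[4-(benzyloxy)-3,5-dimethoxyphenyl]-6,8-dimethoxy-2-{[(triisopropylsilyl)oxy]methyl}-1,2,3,4-tetrahydronaphthalen-3-yl]methanol (key-step product) | COc1cc([C@@H]2c3c(cc(OC)c(OCc4ccccc4)c3OC)C[C@H](CO)[C@H]2CO[Si](C(C)C)(C(C)C)C(C)C)cc(OC)c1OCc1ccccc1 | intermediate
19 | (1R,2S,3S)-7-(benzyloxy)-1-[4-(benzyloxy)-3,5-dimethoxyphenyl]-3-[(benzyloxy)methyl]-6,8-dimethoxy-2-{[(triisopropylsilyl)oxy]methyl}tetralin | COc1cc([C@@H]2c3c(cc(OC)c(OCc4ccccc4)c3OC)C[C@H](COCc3ccccc3)[C@H]2CO[Si](C(C)C)(C(C)C)C(C)C)cc(OC)c1OCc1ccccc1 | intermediate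
20 | [(1R,2S,3S)-7-(benzyloxy)-1-[4-(benzyloxy)-3,5-dimethoxyphenyl]-3-[(benzyloxy)methyl]-6,8-dimethoxy-1,2,3,4-tetrahydronaphthalen-2-yl]methanol | COc1cc([C@@H]2c3c(cc(OC)c(OCc4ccccc4)c3OC)C[C@H](COCc3ccccc3)[C@H]2CO)cc(OC)c1OCc1ccccc1 | intermediate
21 | [(1R,2S,3S)-7-(benzyloxy)-1-[4-(benzyloxy)-3,5-dimethoxyphenyl]-3-[(benzyloxy)methyl]-6,8-dimethoxy-1,2,3,4-tetrahydronaphthalen-2-yl]methyl hydrogen sulfate | COc1cc([C@@H]2c3c(cc(OC)c(OCc4ccccc4)c3OC)C[C@H](COCc3ccccc3)[C@H]2COS(=O)(=O)O)cc(OC)c1OCc1ccccc1 | intermediate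
22 | [(1R,2S,3S)-7-hydroxy-1-(4-hydroxy-3,5-dimethoxyphenyl)-3-(hydroxymethyl)-6,8-dimethoxy-1,2,3,4-tetrahydronaphthalen-2-yl]methyl hydrogen sulfate | COc1cc([C@@H]2c3c(cc(OC)c(O)c3OC)C[C@H](CO)[C@H]2COS(=O)(=O)O)cc(OC)c1O | target

**Step count.** Total: 15 steps. Longest linear sequence: 12 steps (steps 1, 2, 4, 5, 8, 9, 10, 11, 12, 13, 14, 15).

**Steps most likely to fail**

1. Step 11. During ring closure the C1 aryl group can escape the peri C8 methoxy by going pseudo-axial. This would drag the C2 arm axial and steer the carbanion to the other CH2, so that C3 forms with the opposite configuration. A slow closure also leaves room for proton capture by the aryllithium. Fallback: it sets out from 16 and comes back at 18. MgBr2·OEt2 in Et2O opens the oxetane of 16 at either CH2 to two C3-epimeric bromohydrins, which differ in which arm carries bromine and are separated by chromatography: the (3S)-bromohydrin F1, with bromine on the carbon that becomes C4, and the (3R)-bromohydrin F2. KOt-Bu in THF recloses F2 to 16 (Williamson oxetane synthesis) for another pass. F1 is treated with t-BuLi (3.1 equiv, THF, −78 → 0 °C): deprotonation and bromine–lithium exchange give the aryllithium alkoxide F3, which closes ring B by Parham cycloalkylation onto the primary bromide, with C3 already fixed, and gives 18 on work-up.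

2. Step 8. The quinone methide carbon is flanked by the ortho bromine and methoxy of ring A, so enamine attack may be slow and poorly face-selective at C1, and the adduct aldehyde can epimerise at C2 before reduction. Fallback: it sets out from 12 and 9 and comes back at 14. Chlorite oxidation of 12 (NaClO2, NaH2PO4, 2-methylbut-2-ene; Pinnick oxidation) gives 2-(oxetan-3-yl)acetic acid F4. Its pivaloyl mixed anhydride acylates lithiated (S)-4-benzyloxazolidin-2-one to the imide F5. The sodium Z-enolate of F5 (NaN(SiMe3)2, THF, −78 °C) adds 1,6 to 9; the auxiliary fixes C2 as S, and the C1 epimers of the adduct F6 are separated at this stage. LiBH4 in THF/MeOH removes the auxiliary reductively and gives 14.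

3. Step 5. The quinone methide may pick up water or its own phenolic precursor and oligomerise during dehydration and concentration. Fallback: it sets out from 7 and comes back at 9, which is then formed inside the flask of step 8. After desilylation of 7 to 8, sodium 4-methylbenzenesulfinate in aqueous formic acid converts the carbinol into the bench-stable sulfone F7, a known latent quinone methide. In step 8, F7 is stirred with aqueous NaHCO3, 12 and the amine catalyst; base-induced 1,6-elimination of sulfinate releases 9 at low concentration, where it is consumed as it forms.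

**Further compounds**

F1 | step 11 | (2S,3S,4R)-4-[3-(benzyloxy)-6-bromo-2,4-dimethoxyphenyl]-4-[4-(benzyloxy)-3,5-dimethoxyphenyl]-2-(bromomethyl)-3-{[(triisopropylsilyl)oxy]methyl}butan-1-ol | COc1cc([C@@H]([C@H](CO[Si](C(C)C)(C(C)C)C(C)C)[C@H](CBr)CO)c2c(Br)cc(OC)c(OCc3ccccc3)c2OC)cc(OC)c1OCc1ccccc1
F2 | step 11 | (2R,3S,4R)-epimer of F1 at the bromomethyl-bearing carbon | COc1cc([C@@H]([C@H](CO[Si](C(C)C)(C(C)C)C(C)C)[C@@H](CBr)CO)c2c(Br)cc(OC)c(OCc3ccccc3)c2OC)cc(OC)c1OCc1ccccc1
F3 | step 11 | C4a-lithio lithium alkoxide from F1 | COc1cc([C@@H]([C@H](CO[Si](C(C)C)(C(C)C)C(C)C)[C@H](CBr)CO[Li])c2c([Li])cc(OC)c(OCc3ccccc3)c2OC)cc(OC)c1OCc1ccccc1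
F4 | step 8 | 2-(oxetan-3-yl)acetic acid | OC(=O)CC1COC1
F5 | step 8 | (S)-4-benzyl-3-[2-(oxetan-3-yl)acetyl]oxazolidin-2-one | O=C(CC1COC1)N1[C@@H](Cc2ccccc2)COC1=O
F6 | step 8 | (S)-4-benzyl-3-[(2S,3R)-3-[3-(benzyloxy)-6-bromo-2,4-dimethoxyphenyl]-3-(4-hydroxy-3,5-dimethoxyphenyl)-2-(oxetan-3-yl)propanoyl]oxazolidin-2-one | COc1cc([C@@H]([C@H](C(=O)N2[C@@H](Cc3ccccc3)COC2=O)C2COC2)c2c(Br)cc(OC)c(OCc3ccccc3)c2OC)cc(OC)c1O
F7 | step 5 | racemic 4-{[3-(benzyloxy)-6-bromo-2,4-dimethoxyphenyl](4-methylbenzenesulfonyl)methyl}-2,6-dimethoxyphenol | COc1cc(C(c2c(Br)cc(OC)c(OCc3ccccc3)c2OC)S(=O)(=O)c2ccc(C)cc2)cc(OC)c1O
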